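**Analysis of the target**

Target 16 is an achiral flavone: pyranone ring C (O1, C2, C3, C4, C4a, C8a) is fused to benzene ring A (C4a, C5, C6, C7, C8, C8a) and carries ring B at C2. There is no stereocentre, so the problem is one of regiochemistry. Ring A is hexasubstituted: C4a bears the C4 carbonyl carbon, C5, C7 and C8 bear methoxy groups, C6 a free hydroxyl and C8a the ring oxygen O1, so exactly one of five contiguous oxygens must stay unmethylated. The feature the route is built on is that C6–OH and C8a–O1 are para to each other and bracket the vicinal C7–OMe/C8–OMe pair. This is the pattern of a hydroquinone grown from the four carbons of dimethyl squarate (8 below), whose two former carbonyl oxygens differ by origin from its two methoxy groups; C5(OMe)–C4a is then a two-carbon enol ether unit. Ring B is 1',2',6'-trisubstituted, so the C2–C1' bond is flanked by 2'-OH and 6'-OMe, and the 2'-OH can compete with the C8a oxygen when an open-chain 1,3-dicarbonyl precursor is cyclized. The 6-hydroxyl para to O1 makes ring A an easily oxidized p-alkoxyphenol, the pyranone opens in strong base, and the 5-OMe peri to C4=O is the ether most easily cleaved by Lewis acids, so a late selective demethylation would hit C5, not C6. Classical electrophilic chemistry on a polymethoxybenzene cannot tell the ring A positions apart, which is what makes the synthesis hard.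

**Retrosynthetic reasoning**

16 from 15: only the methoxymethyl ether on the 2'-oxygen is removed. The mask is needed because a free 2'-OH would quench the organolithium steps and could interfere with ring C closure; it comes off in dilute acid, which the flavone and all methyl ethers tolerate.

15 from 11 (through 14, 13 and 12): first the O1–C2 bond is cut, giving the 2-hydroxyaryl ynone 14, whose only hydroxyl ortho to the acyl group is the one on C8a. Ring A is then cut at C5–C6 (retro-6π electrocyclization, dienone 13 to dienylketene 12) and the C6–C8a bond is re-formed (retro-4π opening), which turns ring A into the cyclobutenone of 11. This cut is chosen because it makes C6, C7, C8 and C8a a squarate unit: the C6 oxygen is born as a ketene carbonyl and therefore appears as the free phenol, while C7 and C8 already carry their methoxy groups. No selective deprotection on ring A is ever needed. The forward reaction must open the four-membered ring with the alkenyl group turned inward, close ring A, aromatize it and close ring C in the 6-endo mode.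

11 from 10: the C4 ketone is traced back to a secondary alcohol, because an ynone cannot be carried through an organolithium step. The oxidation is placed before the ring expansion because the cyclobutenone is a form of the hydroquinone that an oxidant cannot touch.

10 from 8 and 9: the C4a–C8a bond is cut. Alkenyllithium 9 adds to one of the two equivalent carbonyl groups of symmetrical 8, so no regiochemical question arises. 9 comes from bromide 7 by deprotonation and bromine–lithium exchange.

7 from 5 and 6: the C3–C4 bond is cut to an acetylide and an aldehyde. The three-carbon piece 5 supplies C4 (aldehyde carbon), C4a (bromine-bearing carbon) and C5 with its methoxy group already in place. 5 comes in one step from symmetrical 4, and 6 from alkyne 3, made from aldehyde 1 via 2; the hindered C2–C1' bond is bought with the ring B aldehyde.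

**Alternatives that were turned down**

Alternative 1: the textbook disconnection cuts O1–C2 and C2–C3. Acetophenone A1 would be acylated with aroyl chloride A2, the ester rearranged to diketone A3 (Baker–Venkataraman) and A3 cyclodehydrated. It was turned down because the key step builds only ring C, while all the difficulty sits in A1. A1 must be made by stepwise electrophilic substitution and oxidation of a less oxygenated acetophenone (an Elbs-type hydroxylation para to a phenol, then selective benzylation of one of two hydroxyls), a long linear sequence with weak regiochemical control. Transfer of the doubly ortho-substituted aroyl group of A2 is also hindered.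

Alternative 2: a Dötz benzannulation would build ring A from open-chain pieces. Chromium carbene complex A4, (CO)5Cr=C(OCH2Ph)C(OMe)=CH(OMe), and alkoxyalkyne A5 would give phenol A6 by alkyne insertion, CO insertion and electrocyclization. The inserted CO would become C8a–OH and the carbene carbon C6. It was turned down because every assignment of a para pair (C5/C8 or C6/C8a) to carbene carbon and CO demands a 1,2-dialkoxyvinyl carbene ligand and an alkoxy- or dialkoxyalkyne. The regiochemistry of such alkynes follows electronic as much as steric effects and is not secured. The chromium is stoichiometric, and A6 still needs several steps to reach ring C.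

Alternative 3: ring A could be annulated onto a preformed ring C. Bromopyranone A8 would be lithiated at its C5 and added to the unsymmetrical squarate A7; thermal ring expansion would give flavone A9. It was turned down because the two carbonyl groups of A7 differ only in the remote alkyl group of an ether, so the C6 and C7 oxygens would be scrambled. Even the right isomer A9 has hydroxyls at C5 and C8 that both need methylation (C5–OH is chelated to C4=O, and the 5,8-hydroquinone is oxidized easily) before debenzylation. Lithiated 4-pyranones also tend to ring-open, and A8 needs its own synthesis. The chosen mapping avoids all of this by making C6 and C8a the carbonyl carbons of symmetrical 8.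

Key step: step 7

Remark on the chemistry: the enol ether double bond of 5, 7, 9, 10 and 11 is drawn with methoxy cis to bromine (or to the atom that replaces it). Either geometry would serve, because C5 becomes an aromatic carbon in step 7.

**Route**

Step 1
Reactants: 1 2-hydroxy-6-methoxybenzaldehyde
Product: 2 2-methoxy-6-(methoxymethoxy)benzaldehyde
Conditions: MOMCl, iPr2NEt, CH2Cl2, 0 °C to rt
Reagents that add atoms: chloromethyl methyl ether, COCCl
Why: O-alkylation of the phenol (methoxymethyl protection); the ether survives organolithium reagents, keeps the 2'-oxygen out of the later ring closures and is removed by dilute acid.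

Step 2
Reactants: 2 2-methoxy-6-(methoxymethoxy)benzaldehyde
Product: 3 2-ethynyl-1-methoxy-3-(methoxymethoxy)benzene
Conditions: dimethyl (1-diazo-2-oxopropyl)phosphonate, K2CO3, MeOH, rt
Reagents that add atoms: dimethyl (1-diazo-2-oxopropyl)phosphonate, COP(=O)(OC)C(=[N+]=[N-])C(C)=O
Why: Seyferth–Gilbert homologation in the Ohira–Bestmann variant turns the aryl aldehyde into the terminal alkyne in one step under carbonate conditions that leave the acetal untouched.

Step 3
Reactants: 4 2-bromomalonaldehyde
Product: 5 (Z)-2-bromo-3-methoxyprop-2-enal
Conditions: TMSCHN2 (2 M in hexanes), MeOH/CH2Cl2, 0 °C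
Reagents that add atoms: (trimethylsilyl)diazomethane, C[Si](C)(C)C=[N+]=[N-]
Why: 4 exists as its enol, a strong vinylogous formic acid, and should be O-methylated like a carboxylic acid or an enolized 1,3-diketone; its two oxygens are equivalent, so only one constitution can form, and the isomer with methoxy trans to the formyl group is expected.

Step 4
Reactants: 3 2-ethynyl-1-methoxy-3-(methoxymethoxy)benzene, 5 (Z)-2-bromo-3-methoxyprop-2-enal
Product: 7 (1Z)-2-bromo-1-methoxy-5-[2-methoxy-6-(methoxymethoxy)phenyl]pent-1-en-4-yn-3-ol (racemic), via lithium acetylide 6 (not isolated)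
Conditions: 3, n-BuLi, THF, −78 °C; then 5, −78 °C; H2O quench; Et3N-deactivated silica
Reagents that add atoms: none
Why: 1,2-addition of a lithium acetylide to an aldehyde; at −78 °C the formyl carbon of the vinylogous formate is the hard electrophilic site, and a neutral work-up protects the acid-labile hydroxy enol ether.

Step 5
Reactants: 7 (1Z)-2-bromo-1-methoxy-5-[2-methoxy-6-(methoxymethoxy)phenyl]pent-1-en-4-yn-3-ol, 8 dimethyl squarate (3,4-dimethoxycyclobut-3-ene-1,2-dione)
Product: 10 4-hydroxy-4-{(1Z)-3-hydroxy-1-methoxy-5-[2-methoxy-6-(methoxymethoxy)phenyl]pent-1-en-4-yn-2-yl}-2,3-dimethoxycyclobut-2-en-1-one (mixture of diastereomers), via dilithio alkenyllithium alkoxide 9 (not isolated)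
Conditions: 7, n-BuLi (1 equiv) then t-BuLi (2 equiv), THF, −78 °C; cannulate into 8, THF, −78 °C; AcOH, −78 °C
Reagents that add atoms: none
Why: O-deprotonation and bromine–lithium exchange with retention of geometry give the oxido alkenyllithium (as with dianions of 2-bromoallylic alcohols), in which lithium cis to methoxy is chelated and resists elimination; it adds 1,2 to one of the two equivalent carbonyl groups of 8, the standard entry to 4-hydroxycyclobutenones. The two stereocentres formed are of no consequence, since one is oxidized in step 6 and the other becomes aromatic in step 7.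

Step 6
Reactants: 10 4-hydroxy-4-{(1Z)-3-hydroxy-1-methoxy-5-[2-methoxy-6-(methoxymethoxy)phenyl]pent-1-en-4-yn-2-yl}-2,3-dimethoxycyclobut-2-en-1-one
Product: 11 4-hydroxy-2,3-dimethoxy-4-{(1E)-1-methoxy-5-[2-methoxy-6-(methoxymethoxy)phenyl]-3-oxopent-1-en-4-yn-2-yl}cyclobut-2-en-1-one (racemic)
Conditions: MnO2 (activated, excess), CH2Cl2, rt
Reagents that add atoms: none
Why: MnO2 oxidation is selective for the secondary alcohol that is both allylic and propargylic; the tertiary cyclobutenol cannot be oxidized, and the ring A carbons are still locked in a cyclobutenone that the oxidant cannot turn into a quinone.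

Step 7
Reactants: 11 4-hydroxy-2,3-dimethoxy-4-{(1E)-1-methoxy-5-[2-methoxy-6-(methoxymethoxy)phenyl]-3-oxopent-1-en-4-yn-2-yl}cyclobut-2-en-1-one
Product: 15 6-hydroxy-5,7,8-trimethoxy-2-[2-methoxy-6-(methoxymethoxy)phenyl]-4H-chromen-4-one, via dienylketene 12 (not isolated), via cyclohexadienone 13 (not isolated), via hydroquinone ynone 14 (not isolated)
Conditions: PhMe (degassed, 0.01 M), 110 °C, Ar; then Et2NH (2 equiv), 25 °C
Reagents that add atoms: none
Why: Heating should open the cyclobutenone by conrotatory 4π cleavage of the C6–C8a bond to dienylketene 12; the hydroxyl on C8a rotates outward as donor groups do, which turns the alkenyl group inward, cis to the ketene. A 6π electrocyclization then joins the ketene carbon C6 to the enol ether carbon C5, the only terminus within reach, to give dienone 13, and transfer of the C5 hydrogen to the C6 oxygen aromatizes it to hydroquinone 14; the closest known reaction type is the Moore ring expansion of 4-alkenyl-4-hydroxycyclobutenones made from squarate esters. Ring A is thus closed with every substituent in place: C7 and C8 methoxy from 8, C5 methoxy from 5, C6 as the free phenol and C8a as the second phenol. Ring C then closes by 6-endo-dig conjugate addition of the C8a hydroxyl to the ynone (O1–C2 bond), the standard cyclization of 2-hydroxyaryl ynones; only this hydroxyl is ortho to the acyl group, so the C6 hydroxyl cannot compete and stays free. The 6-endo mode is favoured over 5-exo closure by the aprotic medium and the secondary amine, which is regenerated. No stereocentre is formed, and the stereocentre and alkene geometry of 11 are erased. An early conjugate addition of the tertiary hydroxyl to the ynone would not divert material, because ring opening, electrocyclization and tautomerization can still follow and end at 15. Exclusion of oxygen protects 14 until it has cyclized.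

Step 8
Reactants: 15 6-hydroxy-5,7,8-trimethoxy-2-[2-methoxy-6-(methoxymethoxy)phenyl]-4H-chromen-4-one
Product: 16 6-hydroxy-2-(2-hydroxy-6-methoxyphenyl)-5,7,8-trimethoxy-4H-chromen-4-one (6,2'-dihydroxy-5,7,8,6'-tetramethoxyflavone)
Conditions: HCl (3 M aq), MeOH, 50 °C
Reagents that add atoms: none
Why: acid-catalysed cleavage of the methoxymethyl acetal by transfer to methanol; the aryl methyl ethers, including the 5-methoxy group peri to the carbonyl, and the pyranone are stable to dilute protic acid.

**Compound list**

1 | 2-hydroxy-6-methoxybenzaldehyde | COc1cccc(O)c1C=O | starting material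
2 | 2-methoxy-6-(methoxymethoxy)benzaldehyde | COCOc1cccc(OC)c1C=O | intermediate
3 | 2-ethynyl-1-methoxy-3-(methoxymethoxy)benzene | COCOc1cccc(OC)c1C#C | intermediate
4 | 2-bromomalonaldehyde (2-bromopropanedial, present as its enol) | O=CC(Br)C=O | starting material
5 | (Z)-2-bromo-3-methoxyprop-2-enal | CO/C=C(\Br)C=O | intermediate
6 | lithium [2-methoxy-6-(methoxymethoxy)phenyl]acetylide | [Li]C#Cc1c(OC)cccc1OCOC | intermediate
7 | (1Z)-2-bromo-1-methoxy-5-[2-methoxy-6-(methoxymethoxy)phenyl]pent-1-en-4-yn-3-ol (racemic) | CO/C=C(\Br)C(O)C#Cc1c(OC)cccc1OCOC | intermediate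
8 | dimethyl squarate (3,4-dimethoxycyclobut-3-ene-1,2-dione) | COC1=C(OC)C(=O)C1=O | starting material
9 | lithium (1E)-2-lithio-1-methoxy-5-[2-methoxy-6-(methoxymethoxy)phenyl]pent-1-en-4-yn-3-olate | CO/C=C(\[Li])C(O[Li])C#Cc1c(OC)cccc1OCOC | intermediate
10 | 4-hydroxy-4-{(1Z)-3-hydroxy-1-methoxy-5-[2-methoxy-6-(methoxymethoxy)phenyl]pent-1-en-4-yn-2-yl}-2,3-dimethoxycyclobut-2-en-1-one (mixture of diastereomers) | CO/C=C(\C1(O)C(OC)=C(OC)C1=O)C(O)C#Cc1c(OC)cccc1OCOC | intermediate
11 | 4-hydroxy-2,3-dimethoxy-4-{(1E)-1-methoxy-5-[2-methoxy-6-(methoxymethoxy)phenyl]-3-oxopent-1-en-4-yn-2-yl}cyclobut-2-en-1-one (racemic) | CO/C=C(\C1(O)C(OC)=C(OC)C1=O)C(=O)C#Cc1c(OC)cccc1OCOC | intermediate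
12 | dienylketene: 4-hydroxy-2,3-dimethoxy-5-(methoxymethylidene)-8-[2-methoxy-6-(methoxymethoxy)phenyl]octa-1,3-dien-7-yne-1,6-dione (ketene carbon cis to C5 across C3=C4) | O=C=C(OC)/C(OC)=C(/O)\C(=C/OC)C(=O)C#Cc1c(OC)cccc1OCOC | intermediate
13 | 4-hydroxy-2,3,6-trimethoxy-5-{3-[2-methoxy-6-(methoxymethoxy)phenyl]prop-2-ynoyl}cyclohexa-2,4-dien-1-one (racemic) | COC1C(=O)C(OC)=C(OC)C(O)=C1C(=O)C#Cc1c(OC)cccc1OCOC | intermediate
14 | 1-(2,5-dihydroxy-3,4,6-trimethoxyphenyl)-3-[2-methoxy-6-(methoxymethoxy)phenyl]prop-2-yn-1-one | COc1c(O)c(OC)c(OC)c(O)c1C(=O)C#Cc1c(OC)cccc1OCOC | intermediate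
15 | 6-hydroxy-5,7,8-trimethoxy-2-[2-methoxy-6-(methoxymethoxy)phenyl]-4H-chromen-4-one | COCOc1cccc(OC)c1-c1cc(=O)c2c(OC)c(O)c(OC)c(OC)c2o1 | intermediate
16 | 6-hydroxy-2-(2-hydroxy-6-methoxyphenyl)-5,7,8-trimethoxy-4H-chromen-4-one | COc1cccc(O)c1-c1cc(=O)c2c(OC)c(O)c(OC)c(OC)c2o1 | target

**Step count and risk**

Total step count: 8. Longest linear sequence: 7 steps (1 to 2 to 3 to 7 to 10 to 11 to 15 to 16); step 3 (4 to 5) is a one-step side branch.

Step 7 (key step). Most likely to go wrong:
- consumption of the ketene by other paths (inward rotation of the hydroxyl and lactonization, or intermolecular trapping by a hydroxyl);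
- thermal degradation of the ynone;
- air oxidation at the hydroquinone stage;
- closure of ring C in the 5-exo mode.

The fallback divides the cascade and caps the hydroxyl that causes these losses. It sets out from 11, which is silylated (TMSCl, imidazole, DMF, 0 °C) to the tertiary trimethylsilyl ether F1. Thermolysis of F1 in toluene at 110 °C should give the monosilylated hydroquinone ynone F2 (C8a–OSiMe3, C6–OH) with no free hydroxyl near the ketene and ring A held as a monoether. Fluoride (TBAF, THF, 0 °C) then frees the C8a phenoxide, which closes ring C in the aprotic medium. The fallback comes back to the route at 15.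

Step 5. Most likely to go wrong: the secondary alkoxide attacks the vinylogous ester carbon of the cyclobutenone in the adduct, with loss of methoxide; or the alkenyllithium loses lithium methoxide or is protonated before it adds. The fallback removes the alkoxide and sets out from 7: silylation (TBSCl, imidazole, DMF) gives the tert-butyldimethylsilyl ether F3; exchange (t-BuLi, 2 equiv, THF, −78 °C) gives the monolithio species F4; addition to 8 and an acetic acid quench give the silylated adduct F5; HF·pyridine in THF at 0 °C removes the silyl group. It comes back at 10.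

Step 4. Most likely to go wrong: acid-catalysed allylic transposition and hydrolysis of the hydroxy enol ether during work-up and chromatography, and to a lesser extent addition–elimination at the methoxy-bearing carbon. The fallback avoids isolation. It sets out from 6 and 5: the lithium alkoxide formed at −78 °C is not quenched but treated in the same flask with t-BuLi (2 equiv) and then transferred onto 8 as in step 5. It comes back at 9 and makes no new compound (entry F0).

Step 3. Most likely to go wrong: attack of the diazo reagent on the formyl group, or partial acetal formation in methanol, so that a mixture results. The fallback goes through full acetalization and sets out from 4: HC(OMe)3, MeOH and catalytic TsOH should give (Z)-2-bromo-1,3,3-trimethoxyprop-1-ene F6, which has no free carbonyl and can be distilled. Partial hydrolysis (aqueous HCO2H, 0 °C) passes through a symmetrical alkoxyallyl cation, so water attack at either end gives the same aldehyde. It comes back at 5.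

**Further compounds**

F1 | step 7 | 2,3-dimethoxy-4-{(1E)-1-methoxy-5-[2-methoxy-6-(methoxymethoxy)phenyl]-3-oxopent-1-en-4-yn-2-yl}-4-[(trimethylsilyl)oxy]cyclobut-2-en-1-one | CO/C=C(\C1(O[Si](C)(C)C)C(OC)=C(OC)C1=O)C(=O)C#Cc1c(OC)cccc1OCOC
F2 | step 7 | 1-{5-hydroxy-3,4,6-trimethoxy-2-[(trimethylsilyl)oxy]phenyl}-3-[2-methoxy-6-(methoxymethoxy)phenyl]prop-2-yn-1-one | COc1c(O)c(OC)c(OC)c(O[Si](C)(C)C)c1C(=O)C#Cc1c(OC)cccc1OCOC
F3 | step 5 | {[(1Z)-2-bromo-1-methoxy-5-[2-methoxy-6-(methoxymethoxy)phenyl]pent-1-en-4-yn-3-yl]oxy}(tert-butyl)dimethylsilane | CO/C=C(\Br)C(O[Si](C)(C)C(C)(C)C)C#Cc1c(OC)cccc1OCOC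
F4 | step 5 | {(1E)-3-[(tert-butyldimethylsilyl)oxy]-1-methoxy-5-[2-methoxy-6-(methoxymethoxy)phenyl]pent-1-en-4-yn-2-yl}lithium | CO/C=C(\[Li])C(O[Si](C)(C)C(C)(C)C)C#Cc1c(OC)cccc1OCOC
F5 | step 5 | 4-{(1Z)-3-[(tert-butyldimethylsilyl)oxy]-1-methoxy-5-[2-methoxy-6-(methoxymethoxy)phenyl]pent-1-en-4-yn-2-yl}-4-hydroxy-2,3-dimethoxycyclobut-2-en-1-one | CO/C=C(\C1(O)C(OC)=C(OC)C1=O)C(O[Si](C)(C)C(C)(C)C)C#Cc1c(OC)cccc1OCOC
F0 | step 4 | none | none
F6 | step 3 | (Z)-2-bromo-1,3,3-trimethoxyprop-1-ene | CO/C=C(\Br)C(OC)OC
A1 | alternative 1 | 1-[5-(benzyloxy)-2-hydroxy-3,4,6-trimethoxyphenyl]ethan-1-one | CC(=O)c1c(O)c(OC)c(OC)c(OCc2ccccc2)c1OC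
A2 | alternative 1 | 2-(benzyloxy)-6-methoxybenzoyl chloride | COc1cccc(OCc2ccccc2)c1C(Cl)=O
A3 | alternative 1 | 1-[5-(benzyloxy)-2-hydroxy-3,4,6-trimethoxyphenyl]-3-[2-(benzyloxy)-6-methoxyphenyl]propane-1,3-dione | COc1cccc(OCc2ccccc2)c1C(=O)CC(=O)c1c(O)c(OC)c(OC)c(OCc2ccccc2)c1OC
A4 | alternative 2 | pentacarbonyl[(benzyloxy)(1,2-dimethoxyethenyl)methylidene]chromium, (CO)5Cr=C(OCH2Ph)C(OMe)=CH(OMe) | COC=C(OC)C(OCc1ccccc1)=[Cr].[C-]#[O+].[C-]#[O+].[C-]#[O+].[C-]#[O+].[C-]#[O+]
A5 | alternative 2 | 3,3-diethoxy-1-methoxyprop-1-yne | CCOC(OCC)C#COC
A6 | alternative 2 | 4-(benzyloxy)-6-(diethoxymethyl)-2,3,5-trimethoxyphenol | CCOC(OCC)c1c(O)c(OC)c(OC)c(OCc2ccccc2)c1OC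
A7 | alternative 3 | 3-(benzyloxy)-4-methoxycyclobut-3-ene-1,2-dione | COC1=C(OCc2ccccc2)C(=O)C1=O
A8 | alternative 3 | 5-bromo-2-[2-methoxy-6-(methoxymethoxy)phenyl]-4H-pyran-4-one | COCOc1cccc(OC)c1-c1cc(=O)c(Br)co1
A9 | alternative 3 | 6-(benzyloxy)-5,8-dihydroxy-7-methoxy-2-[2-methoxy-6-(methoxymethoxy)phenyl]-4H-chromen-4-one | COCOc1cccc(OC)c1-c1cc(=O)c2c(O)c(OCc3ccccc3)c(OC)c(O)c2o1
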